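**Retrosynthetic overview**
1. GA93 ⇐ hydroxyl-directed epoxidation of a 1β-hydroxy-Δ2 19,10-lactone, which comes from a Δ1(10),2-diene 7,19-diacid by β-epoxidation of C-1=C-10 and anti opening at C-10 by the C-19 acid.
2. Ring A and C-4 ⇐ intramolecular Diels–Alder of a 7-O-(E)-3-chloroacrylate onto a ring-B 1-vinylcyclopentene, then eliminative α-methylation, C-7 oxidation and C-6 epimerisation.
3. Diene ⇐ C-10 ketone (enol triflate, Stille); ring D ⇐ SmI2 ketyl–alkyne cyclisation of a C-8 propargyl C-13 ketone.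
4. C-8 quaternary centre ⇐ Claisen rearrangement with chirality transfer from a 10β allylic alcohol made by a ketoreductase; ring C ⇐ Birch reduction of an anisole.
5. Ring B ⇐ Friedel–Crafts closure of an arylsuccinate whose C-6 centre comes from a conjugate arylation catalysed by [RhCl(C2H4)2]2 and a chiral diene ligand. Ring order: C (arene) → B → D → A with δ-lactone → γ-lactone → epoxide.

Assumption: the target gibberellin is written GA93; intermediates are described with the gibberellane numbering of the target (C-1 to C-19; α = face of the lactone bridge, β = face of H-5, H-9 and the C-15/C-16 bridge), and the SMILES strings give the definitive stereochemistry.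

**Route**

Step 1
Reactants: 1 3-methoxyphenylboronic acid; 2 di-tert-butyl fumarate
Product: 3 di-tert-butyl (R)-2-(3-methoxyphenyl)succinate
Conditions: [RhCl(C2H4)2]2 (1.5 mol %), chiral diene 2,5-dibenzylbicyclo[2.2.2]octa-2,5-diene (the enantiomer that gives the R ester), KOH (10 mol %), dioxane/H2O 10:1, 50 °C
Reagents that add atoms: none
Why: Hayashi–Miyaura asymmetric 1,4-addition, in which the aryl–rhodium/chiral diene complex selects one enantiotopic face of the fumarate and sets C-6 (about 90% ee, raised later by crystallisation and by step 3).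

Step 2
Reactants: 3 di-tert-butyl (R)-2-(3-methoxyphenyl)succinate
Product: 5 (R)-6-methoxy-3-oxo-2,3-dihydro-1H-indene-1-carboxylic acid, via arylsuccinic acid 4 (not isolated)
Conditions: TFA, CH2Cl2, rt; evaporate; Eaton's reagent (P2O5 in MeSO3H), 40 °C; recrystallise
Reagents that add atoms: none
Why: acidolysis of the tert-butyl esters, then intramolecular Friedel–Crafts acylation by the CH2CO2H arm para to the methoxy group closes ring B without enolising C-6.

Step 3
Reactants: 5 (R)-6-methoxy-3-oxo-2,3-dihydro-1H-indene-1-carboxylic acid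
Product: 6 (1R,3R)-3-hydroxy-6-methoxy-2,3-dihydro-1H-indene-1-carboxylic acid (trans)
Conditions: ketoreductase (NADPH-dependent, R-selective), NADP+ (cat.), isopropanol (10 vol %), phosphate buffer pH 7, 30 °C
Reagents that add atoms: none
Why: enzymatic carbonyl reduction by a ketoreductase under catalyst control gives the 10β (trans) alcohol that hydride reagents (cis-selective) do not give, and turns the minor enantiomer of 5 into a separable cis diastereomer.

Step 4
Reactants: 6 (1R,3R)-3-hydroxy-6-methoxy-2,3-dihydro-1H-indene-1-carboxylic acid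
Product: 7 (1R,3R)-3-(hydroxymethyl)-5-methoxy-2,3-dihydro-1H-inden-1-ol
Conditions: LiAlH4, THF, 0 °C to reflux; aqueous NaOH work-up
Reagents that add atoms: none
Why: hydride reduction of the carboxylic acid to the primary alcohol leaves both stereocentres untouched.

Step 5
Reactants: 7 (1R,3R)-3-(hydroxymethyl)-5-methoxy-2,3-dihydro-1H-inden-1-ol
Product: 8 (1R,3R)-5-methoxy-3-[(triisopropylsilyloxy)methyl]-2,3-dihydro-1H-inden-1-ol
Conditions: triisopropylsilyl chloride (1.05 equiv), imidazole, CH2Cl2, 0 °C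
Reagents that add atoms: triisopropylsilyl chloride, CC(C)[Si](Cl)(C(C)C)C(C)C
Why: silyl ether formation, in which the bulky chloride reacts only with the primary hydroxyl.

Step 6
Reactants: 8 (1R,3R)-5-methoxy-3-[(triisopropylsilyloxy)methyl]-2,3-dihydro-1H-inden-1-ol
Product: 9 (1R,3R)-5-methoxy-3-[(triisopropylsilyloxy)methyl]-2,3,4,7-tetrahydro-1H-inden-1-ol
Conditions: BuLi (1.05 equiv), THF, −78 °C; then Li, liquid NH3, t-BuOH, −78 to −33 °C; NH4Cl
Reagents that add atoms: none
Why: Birch reduction puts the methoxy group and both ring-fusion carbons on double bonds (enol ether at C-12/C-13, tetrasubstituted C-8=C-9), while the benzylic oxygen survives as its lithium alkoxide.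

Step 7
Reactants: 9 (1R,3R)-5-methoxy-3-[(triisopropylsilyloxy)methyl]-2,3,4,7-tetrahydro-1H-inden-1-ol
Product: 11 2-[5-methoxy-3-(triisopropylsilyloxymethyl)-2,3,4,7-tetrahydro-3aH-inden-3a-yl]acetaldehyde (3,3a-trans; C-8 β-CH2CHO; C-9=C-10), via allyl vinyl ether 10 (not isolated)
Conditions: [Ir(cod)Cl]2 (1 mol %), Na2CO3 (0.6 equiv), vinyl acetate, toluene, 100 °C; then xylene, 150 °C, sealed tube
Reagents that add atoms: vinyl acetate, CC(=O)OC=C
Why: transfer vinylation then Claisen rearrangement, whose suprafacial [3,3] shift carries the 10β C–O chirality to C-8, so the new CH2CHO is β and trans to the 6α-CH2OSi group.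

Step 8
Reactants: 11 angular aldehyde
Product: 12 bis-dioxolane (C-13 ethylene ketal in place of the enol ether; C-16 ethylene acetal; C-9=C-10)
Conditions: ethylene glycol (10 equiv), PPTS (cat.), benzene, reflux, Dean–Stark
Reagents that add atoms: ethylene glycol, OCCO
Why: acid-catalysed acetalisation converts the methyl enol ether and the aldehyde into dioxolanes, masking both carbonyls for the hydroboration.

Step 9
Reactants: 12 bis-dioxolane
Product: 13 10β-alcohol of the bis-dioxolane (H-9β; cis-hydrindane)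
Conditions: BH3·THF (2 equiv), THF, 0 °C to rt; then NaOH (aq), H2O2, 0 °C
Reagents that add atoms: hydrogen peroxide, OO
Why: hydroboration–oxidation places boron on the less substituted C-10 and adds syn from the β face, away from C-14 of ring C and the 6α side chain (a C-9 epimer would be corrected in step 13).

Step 10
Reactants: 13 10β-alcohol of the bis-dioxolane
Product: 14 10β-hydroxy 13-ketone 16-aldehyde (in equilibrium with its 10,16-lactol)
Conditions: AcOH/THF/H2O 3:1:1, 50 °C
Reagents that add atoms: water, O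
Why: acetal hydrolysis frees the C-13 ketone and the C-16 aldehyde while the primary triisopropylsilyl ether stays intact.

Step 11
Reactants: 14 10β-hydroxy 13-ketone 16-aldehyde
Product: 15 10β-hydroxy 13-ketone with C-8 β-propargyl group
Conditions: dimethyl (1-diazo-2-oxopropyl)phosphonate (1.5 equiv), K2CO3, MeOH, 0 °C to rt
Reagents that add atoms: dimethyl (1-diazo-2-oxopropyl)phosphonate, CC(=O)C(=[N+]=[N-])P(=O)(OC)OC
Why: Ohira–Bestmann (Seyferth–Gilbert) homologation converts the aldehyde (drawn from the lactol) into the terminal alkyne, adding C-17, faster than any ketone reacts.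

Step 12
Reactants: 15 propargyl ketone
Product: 16 tricyclic B/C/D diol (13-OH; 16-methylene; 10β-OH; 6α-CH2OSi(CHMe2)3)
Conditions: SmI2 (3 equiv), HMPA, t-BuOH (3 equiv), THF, 0 °C to rt
Reagents that add atoms: none
Why: ketyl–alkyne reductive cyclisation (5-exo-dig) closes ring D, and because the propargyl arm can only bridge on the β face the C-13 configuration is fixed.

Step 13
Reactants: 16 tricyclic diol
Product: 17 tricyclic 10-ketone (13-OH; H-9β)
Conditions: Dess–Martin periodinane (1.3 equiv), CH2Cl2, rt; then DBU (0.2 equiv), rt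
Reagents that add atoms: none
Why: Dess–Martin oxidation touches only the secondary alcohol, and DBU equilibrates C-9 to the more stable cis-fused hydrindanone.

Step 14
Reactants: 17 tricyclic 10-ketone
Product: 18 C-10 enol triflate (C-5=C-10)
Conditions: KN(SiMe3)2 (2.2 equiv), THF, −78 °C; PhNTf2 (1.1 equiv), −78 to 0 °C
Reagents that add atoms: N-phenylbis(trifluoromethanesulfonimide), O=S(=O)(N(c1ccccc1)S(=O)(=O)C(F)(F)F)C(F)(F)F
Why: kinetic enolisation occurs at the C-5 methylene rather than the hindered C-9 methine, and the enolate is trapped as its triflate while the tertiary alkoxide stays untouched.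

Step 15
Reactants: 18 enol triflate
Product: 19 C-10 vinyl diene (C-5=C-10–C-1=C-2; silyl ether)
Conditions: Bu3SnCH=CH2 (1.5 equiv), Pd(PPh3)4 (5 mol %), LiCl (3 equiv), THF, 65 °C
Reagents that add atoms: tributyl(vinyl)stannane, C=C[Sn](CCCC)(CCCC)CCCC
Why: Stille coupling of the enol triflate installs C-1/C-2 and completes the diene for ring A.

Step 16
Reactants: 19 C-10 vinyl diene
Product: 20 dienediol (6α-CH2OH; 13-OH)
Conditions: Bu4NF (1.5 equiv), THF, 0 °C to rt
Reagents that add atoms: none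
Why: fluoride cleaves the primary silyl ether to free the C-7 hydroxyl.

Step 17
Reactants: 20 dienediol; 21 (E)-3-chloroacrylic acid
Product: 22 7-O-[(E)-3-chloroacryloyl] ester of the dienediol
Conditions: DCC (1.2 equiv), DMAP (5 mol %), CH2Cl2, 0 °C
Reagents that add atoms: none
Why: Steglich esterification acylates the primary alcohol only, as the tertiary bridgehead 13-OH is inert.

Step 18
Reactants: 22 chloroacrylate
Product: 23 13-O-triethylsilyl chloroacrylate
Conditions: Et3SiOTf (1.5 equiv), 2,6-lutidine, CH2Cl2, −78 to 0 °C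
Reagents that add atoms: triethylsilyl trifluoromethanesulfonate, CC[Si](CC)(CC)OS(=O)(=O)C(F)(F)F
Why: silylation of the tertiary allylic alcohol keeps it from directing the later epoxidations to C-16=C-17.

Step 19
Reactants: 23 13-O-triethylsilyl chloroacrylate
Product: 24 Diels–Alder adduct (3β-chloro 19→7 δ-lactone; C-1=C-10; H-4β; H-5β)
Conditions: toluene (0.005 M), propylene oxide, BHT, sealed tube, 160 °C
Reagents that add atoms: none
Why: intramolecular Diels–Alder in which the short ester tether on the α face of C-6 delivers the dienophile to the α face of C-5, closing ring A and setting H-5β (C-3 and C-4 are reset in step 20).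

Step 20
Reactants: 24 Diels–Alder adduct
Product: 26 4β-methyl-Δ1(10),2-diene 19→7 δ-lactone (13-OSiEt3), via unsaturated lactone 25 (not isolated)
Conditions: LiN(CHMe2)2 (3.2 equiv), THF/HMPA, −78 °C; MeI (6 equiv), −78 to −40 °C
Reagents that add atoms: iodomethane, CI
Why: E1cB loss of chloride, γ-deprotonation at doubly allylic C-2 and deconjugative α-methylation on the face of H-5 (β) set C-4 with the methyl β and the carbonyl α.

Step 21
Reactants: 26 diene δ-lactone
Product: 28 allyl 19-ester 7-alcohol (6α-CH2OH; Δ1(10),2-diene), via lithium carboxylate 27 (not isolated)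
Conditions: LiOH (1.5 equiv), THF/MeOH/H2O, 45 °C; evaporate to dryness; allyl bromide (3 equiv), DMF, rt
Reagents that add atoms: lithium hydroxide, [Li+].[OH-]; allyl bromide, C=CCBr
Why: saponification then carboxylate O-alkylation holds the lactone open as an allyl ester, so the hydroxy acid cannot re-lactonise.

Step 22
Reactants: 28 allyl 19-ester 7-alcohol
Product: 30 6β-aldehyde (19-allyl ester), via 6α-aldehyde 29 (not isolated)
Conditions: Dess–Martin periodinane, CH2Cl2, 0 °C to rt; then DBU (0.5 equiv), CH2Cl2, rt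
Reagents that add atoms: none
Why: Dess–Martin oxidation then base epimerisation through the enolate moves the formyl group to the thermodynamic 6β position, trans to the quaternary C-4, which is the natural C-6 configuration.

Step 23
Reactants: 30 6β-aldehyde
Product: 31 7-oic acid 19-allyl ester
Conditions: NaClO2, NaH2PO4, 2-methyl-2-butene (20 equiv), t-BuOH/H2O, 0 °C to rt
Reagents that add atoms: sodium chlorite, [Na+].[O-]Cl=O
Why: Pinnick oxidation gives the acid without epimerisation, the alkene scavenger protecting the diene and the 16-methylene from HOCl.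

Step 24
Reactants: 31 7-oic acid 19-allyl ester
Product: 32 Δ1(10),2-diene 7,19-dioic acid (13-OSiEt3)
Conditions: Pd(PPh3)4 (5 mol %), morpholine (5 equiv), THF, rt
Reagents that add atoms: none
Why: Tsuji–Trost deallylation with zerovalent palladium frees the C-19 acid under neutral conditions.

Step 25
Reactants: 32 diene diacid
Product: 34 1β-hydroxy-13-(triethylsilyloxy)-20-norgibberella-2,16-diene-7,19-dioic acid 19,10-lactone (Δ2 alkene; free 7-oic acid), via 1β,10β-epoxide 33 (not isolated)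
Conditions: mCPBA (1.05 equiv), CH2Cl2, −20 to 0 °C; then rt until lactonised
Reagents that add atoms: 3-chloroperoxybenzoic acid, OOC(=O)c1cccc(Cl)c1
Why: Prilezhaev epoxidation of the trisubstituted C-1=C-10 from the β face (flanked only by H-5 and H-9), then 5-exo anti opening at tertiary C-10 by the α C-19 acid, sets C-10 (O α) and C-1 (OH β).

Step 26
Reactants: 34 1β-hydroxy-13-(triethylsilyloxy)-20-norgibberella-2,16-diene-7,19-dioic acid 19,10-lactone
Product: 35 13-O-triethylsilyl-GA93 (2β,3β-epoxide; 1β-OH; 19,10-lactone; 7-oic acid)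
Conditions: VO(acac)2 (5 mol %), t-BuOOH (1.5 equiv, in decane), CH2Cl2, 0 °C to rt
Reagents that add atoms: tert-butyl hydroperoxide, CC(C)(C)OO
Why: vanadium-catalysed hydroxyl-directed epoxidation delivers oxygen syn to the pseudo-axial 1β-OH, giving the 2β,3β-epoxide and leaving the silylated C-16=C-17 alone.

Step 27
Reactants: 35 13-O-triethylsilyl-GA93
Product: 36 GA93 (2β,3β-epoxy-1β,13-dihydroxy-20-norgibberell-16-ene-7,19-dioic acid 19,10-lactone)
Conditions: HF·pyridine, pyridine, THF, 0 °C to rt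
Reagents that add atoms: none
Why: buffered fluoride desilylation frees the 13-OH without opening the epoxide or the lactone.

**Compound list**
1 | 3-methoxyphenylboronic acid | COc1cccc(c1)B(O)O | starting material
2 | di-tert-butyl fumarate | CC(C)(C)OC(=O)/C=C/C(=O)OC(C)(C)C | starting material
3 | di-tert-butyl (R)-2-(3-methoxyphenyl)succinate | COc1cccc(c1)[C@H](C(=O)OC(C)(C)C)CC(=O)OC(C)(C)C | intermediate
4 | (R)-2-(3-methoxyphenyl)succinic acid | COc1cccc(c1)[C@H](C(=O)O)CC(=O)O | intermediate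
5 | (R)-6-methoxy-3-oxo-2,3-dihydro-1H-indene-1-carboxylic acid | COc1ccc2c(c1)[C@H](C(=O)O)CC2=O | intermediate
6 | (1R,3R)-3-hydroxy-6-methoxy-2,3-dihydro-1H-indene-1-carboxylic acid (trans) | COc1ccc2c(c1)[C@H](C(=O)O)C[C@H]2O | intermediate
7 | (1R,3R)-3-(hydroxymethyl)-5-methoxy-2,3-dihydro-1H-inden-1-ol (trans) | COc1ccc2c(c1)[C@H](CO)C[C@H]2O | intermediate
8 | (1R,3R)-5-methoxy-3-[(triisopropylsilyloxy)methyl]-2,3-dihydro-1H-inden-1-ol | COc1ccc2c(c1)[C@H](CO[Si](C(C)C)(C(C)C)C(C)C)C[C@H]2O | intermediate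
9 | (1R,3R)-5-methoxy-3-[(triisopropylsilyloxy)methyl]-2,3,4,7-tetrahydro-1H-inden-1-ol | COC1=CCC2=C(C1)[C@H](CO[Si](C(C)C)(C(C)C)C(C)C)C[C@H]2O | intermediate
10 | vinyl ether of 9 at the C-10 oxygen | COC1=CCC2=C(C1)[C@H](CO[Si](C(C)C)(C(C)C)C(C)C)C[C@H]2OC=C | intermediate
11 | 2-[5-methoxy-3-(triisopropylsilyloxymethyl)-2,3,4,7-tetrahydro-3aH-inden-3a-yl]acetaldehyde, 3,3a-trans (C-8 β-CH2CHO, C-6 α side chain, C-9=C-10) | O=CC[C@]12CC(OC)=CCC1=CC[C@H]2CO[Si](C(C)C)(C(C)C)C(C)C | intermediate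
12 | bis-dioxolane of 11 (C-13 ethylene ketal, C-16 ethylene acetal) | O1CCOC1C[C@]23CC4(OCCO4)CCC2=CC[C@H]3CO[Si](C(C)C)(C(C)C)C(C)C | intermediate
13 | 10β-alcohol of 12 (H-9β, cis-hydrindane) | O1CCOC1C[C@]23CC4(OCCO4)CC[C@H]2[C@H](O)C[C@H]3CO[Si](C(C)C)(C(C)C)C(C)C | intermediate
14 | 10β-hydroxy 13-ketone 16-aldehyde (C-8 β-CH2CHO) | O=CC[C@]12CC(=O)CC[C@H]1[C@H](O)C[C@H]2CO[Si](C(C)C)(C(C)C)C(C)C | intermediate
15 | 10β-hydroxy 13-ketone with C-8 β-propargyl | C#CC[C@]12CC(=O)CC[C@H]1[C@H](O)C[C@H]2CO[Si](C(C)C)(C(C)C)C(C)C | intermediate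
16 | tricyclic B/C/D diol (13-OH, 16-methylene, 10β-OH, 6α-CH2O-silyl) | C=C1C[C@]23C[C@@]1(O)CC[C@H]2[C@H](O)C[C@H]3CO[Si](C(C)C)(C(C)C)C(C)C | intermediate
17 | tricyclic 10-ketone (13-OH, H-9β) | C=C1C[C@]23C[C@@]1(O)CC[C@H]2C(=O)C[C@H]3CO[Si](C(C)C)(C(C)C)C(C)C | intermediate
18 | C-10 enol triflate (C-5=C-10) | C=C1C[C@]23C[C@@]1(O)CC[C@H]2C(OS(=O)(=O)C(F)(F)F)=C[C@H]3CO[Si](C(C)C)(C(C)C)C(C)C | intermediate
19 | C-10 vinyl diene, triisopropylsilyl ether | C=C1C[C@]23C[C@@]1(O)CC[C@H]2C(C=C)=C[C@H]3CO[Si](C(C)C)(C(C)C)C(C)C | intermediate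
20 | dienediol (6α-CH2OH, 13-OH) | C=C1C[C@]23C[C@@]1(O)CC[C@H]2C(C=C)=C[C@H]3CO | intermediate
21 | (E)-3-chloroacrylic acid | OC(=O)/C=C/Cl | starting material
22 | 7-O-[(E)-3-chloroacryloyl] ester of 20 | C=C1C[C@]23C[C@@]1(O)CC[C@H]2C(C=C)=C[C@H]3COC(=O)/C=C/Cl | intermediate
23 | 13-O-triethylsilyl ether of 22 | C=C1C[C@]23C[C@@]1(O[Si](CC)(CC)CC)CC[C@H]2C(C=C)=C[C@H]3COC(=O)/C=C/Cl | intermediate
24 | Diels–Alder adduct: 3β-chloro 19→7 δ-lactone, C-1=C-10, H-4β, H-5β | C=C1C[C@]23C[C@@]1(O[Si](CC)(CC)CC)CC[C@H]2C1=CC[C@H](Cl)[C@H]4C(=O)OC[C@@H]3[C@@H]14 | intermediate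
25 | Δ1(10),3-diene 19→7 δ-lactone (α,β-unsaturated) | C=C1C[C@]23C[C@@]1(O[Si](CC)(CC)CC)CC[C@H]2C1=CCC=C4C(=O)OC[C@@H]3[C@@H]14 | intermediate
26 | 4β-methyl-Δ1(10),2-diene 19→7 δ-lactone | C=C1C[C@]23C[C@@]1(O[Si](CC)(CC)CC)CC[C@H]2C1=CC=C[C@@]4(C)C(=O)OC[C@@H]3[C@@H]14 | intermediate
27 | lithium 19-carboxylate of the ring-opened 7-alcohol | C=C1C[C@]23C[C@@]1(O[Si](CC)(CC)CC)CC[C@H]2C1=CC=C[C@@](C)(C(=O)[O-])[C@H]1[C@H]3CO.[Li+] | intermediate
28 | allyl 19-ester 7-alcohol (6α-CH2OH) | C=C1C[C@]23C[C@@]1(O[Si](CC)(CC)CC)CC[C@H]2C1=CC=C[C@@](C)(C(=O)OCC=C)[C@H]1[C@H]3CO | intermediate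
29 | 6α-aldehyde, 19-allyl ester | C=C1C[C@]23C[C@@]1(O[Si](CC)(CC)CC)CC[C@H]2C1=CC=C[C@@](C)(C(=O)OCC=C)[C@H]1[C@H]3C=O | intermediate
30 | 6β-aldehyde, 19-allyl ester | C=C1C[C@]23C[C@@]1(O[Si](CC)(CC)CC)CC[C@H]2C1=CC=C[C@@](C)(C(=O)OCC=C)[C@H]1[C@@H]3C=O | intermediate
31 | 7-oic acid 19-allyl ester | C=C1C[C@]23C[C@@]1(O[Si](CC)(CC)CC)CC[C@H]2C1=CC=C[C@@](C)(C(=O)OCC=C)[C@H]1[C@@H]3C(=O)O | intermediate
32 | Δ1(10),2-diene 7,19-dioic acid, 13-O-triethylsilyl | C=C1C[C@]23C[C@@]1(O[Si](CC)(CC)CC)CC[C@H]2C1=CC=C[C@@](C)(C(=O)O)[C@H]1[C@@H]3C(=O)O | intermediate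
33 | 1β,10β-epoxide of 32 | C=C1C[C@]23C[C@@]1(O[Si](CC)(CC)CC)CC[C@H]2[C@]14O[C@@H]4C=C[C@@](C)(C(=O)O)[C@H]1[C@@H]3C(=O)O | intermediate
34 | 1β-hydroxy-13-(triethylsilyloxy)-20-norgibberella-2,16-diene-7,19-dioic acid 19,10-lactone | C=C1C[C@]23C[C@@]1(O[Si](CC)(CC)CC)CC[C@H]2[C@@]12OC(=O)[C@@](C)([C@H]1[C@@H]3C(=O)O)C=C[C@H]2O | intermediate
35 | 13-O-triethylsilyl-GA93 (2β,3β-epoxide, 1β-OH, 19,10-lactone, 7-oic acid) | C=C1C[C@]23C[C@@]1(O[Si](CC)(CC)CC)CC[C@H]2[C@@]12OC(=O)[C@@](C)([C@H]1[C@@H]3C(=O)O)[C@H]1O[C@H]1[C@H]2O | intermediate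
36 | GA93 (2β,3β-epoxy-1β,13-dihydroxy-20-norgibberell-16-ene-7,19-dioic acid 19,10-lactone) | C=C1C[C@]23C[C@@]1(O)CC[C@H]2[C@@]12OC(=O)[C@@](C)([C@H]1[C@@H]3C(=O)O)[C@H]1O[C@H]1[C@H]2O | target

**Totals and risks**

Total step count: 27. Longest linear sequence: 27 steps (fully linear from 1 and 2; 21 joins at step 17).

The three steps most likely to fail are 7, 19 and 25.

Step 7 may fail if vinyl transfer is slow or if the Birch 1,4-diene/enol ether isomerises at 150 °C. The fallback sets out from 9 and returns at 11. Heating 9 with N,N-dimethylacetamide dimethyl acetal in xylene at 140 °C (Eschenmoser–Claisen, no metal and no acid) gives the C-8 β-acetamide F1 by the same suprafacial transfer from the 10β oxygen. Partial reduction of this tertiary amide with Cp2Zr(H)Cl in THF at rt then gives aldehyde 11.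

Step 19 may fail through [1,5]-hydrogen shifts or polymerisation of the diene at 160 °C. The fallback sets out from 20 and returns at 26. The C-7 alcohol is esterified with propiolic acid (DCC, CH2Cl2, 0 °C) to the propiolate F2, which is silylated (Et3SiOTf, 2,6-lutidine) to the 13-O-triethylsilyl propiolate F3. The alkyne dienophile cyclises at about 110 °C in toluene and gives the 1,4-diene lactone 25 directly, with no HCl to lose. Here 25 is isolated and treated with one equivalent less of LiN(CHMe2)2 and MeI as in step 20, giving 26.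

Step 25 may fail if the free acids steer the peracid to the α face or if the other alkenes compete. The fallback sets out from 26 and returns at 35; it epoxidises while the cis-fused δ-lactone still shields the α face. mCPBA on 26 gives the 1β,10β-epoxy δ-lactone F4. LiOH in THF/H2O followed by acidification to pH 4 opens the δ-lactone, and the C-19 acid opens the epoxide at C-10 to give the 1β-hydroxy-Δ2 19,10-lactone 7-alcohol F5 (6α-CH2OH). VO(acac)2 and t-BuOOH give the 2β,3β-epoxy alcohol F6. TEMPO with PhI(OAc)2 oxidises only the primary alcohol to the 6α-aldehyde F7, DBU epimerises it to the 6β-aldehyde F8, and Pinnick oxidation (NaClO2, NaH2PO4, 2-methyl-2-butene) gives 35.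

**Further compounds**
F1 | step 7 | C-8 β-CH2C(O)NMe2 amide from 9 (C-9=C-10, enol ether retained) | CN(C)C(=O)C[C@]12CC(OC)=CCC1=CC[C@H]2CO[Si](C(C)C)(C(C)C)C(C)C
F2 | step 19 | 7-O-propiolate of 20 | C=C1C[C@]23C[C@@]1(O)CC[C@H]2C(C=C)=C[C@H]3COC(=O)C#C
F3 | step 19 | 13-O-triethylsilyl ether of F2 | C=C1C[C@]23C[C@@]1(O[Si](CC)(CC)CC)CC[C@H]2C(C=C)=C[C@H]3COC(=O)C#C
F4 | step 25 | 1β,10β-epoxide of δ-lactone 26 | C=C1C[C@]23C[C@@]1(O[Si](CC)(CC)CC)CC[C@H]2[C@]15O[C@@H]5C=C[C@@]4(C)C(=O)OC[C@@H]3[C@@H]14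
F5 | step 25 | 1β-hydroxy-Δ2 19,10-lactone with 6α-CH2OH, 13-O-triethylsilyl | C=C1C[C@]23C[C@@]1(O[Si](CC)(CC)CC)CC[C@H]2[C@@]12OC(=O)[C@@](C)([C@H]1[C@H]3CO)C=C[C@H]2O
F6 | step 25 | 2β,3β-epoxide of F5 | C=C1C[C@]23C[C@@]1(O[Si](CC)(CC)CC)CC[C@H]2[C@@]12OC(=O)[C@@](C)([C@H]1[C@H]3CO)[C@H]1O[C@H]1[C@H]2O
F7 | step 25 | 6α-aldehyde from F6 | C=C1C[C@]23C[C@@]1(O[Si](CC)(CC)CC)CC[C@H]2[C@@]12OC(=O)[C@@](C)([C@H]1[C@H]3C=O)[C@H]1O[C@H]1[C@H]2O
F8 | step 25 | 6β-aldehyde (C-6 epimer of F7) | C=C1C[C@]23C[C@@]1(O[Si](CC)(CC)CC)CC[C@H]2[C@@]12OC(=O)[C@@](C)([C@H]1[C@@H]3C=O)[C@H]1O[C@H]1[C@H]2O
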